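The route rests on cutting the C9–C10 bond of the eudesmane core (eudesmane numbering throughout). Ring A, with carbon substituents on C4, C5 and C10, its only alkene at C3–C4 and a quaternary C10 para to C3, is the latent form of a 2,3,4-trisubstituted phenol oxygenated at C3. In one operation the para carbon of that phenoxide displaces a primary mesylate at C9: ring B closes, aromaticity is broken and the methyl-bearing quaternary centre C10 is set from C7. The precursor is a phenol carrying C15 as a bulky silyloxymethyl group and, at C5, an (S)-configured chain with C11 as a pivalate and C9 as a mesylate.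

Key step: step 13

Remarks on the chemistry (assumptions)
- β denotes the face of the C10 methyl group, α the opposite face; C14 is the C10 methyl carbon.
- Protecting groups of the precursor: a phenol would be sulfonylated together with C9–OH, so the phenol and C15–OH stay tied in one acetonide until the mesylate is in place. C15 then receives a TBDPS ether, which shields the ortho carbon C4 and is stable to the later acidic carbonylation. C11 is a pivalate, removable in the presence of the silyl ether.
- Assumption: reagent 33 and aldehyde 35 are purchased; the minor C10 epimer of 21 and the minor 3α epimer of 23 are removed by chromatography before C7 becomes epimerisable.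

Step 1
Reactants: 1 2-methylfuran; 2 dimethyl acetylenedicarboxylate
Product: 4 dimethyl 3-hydroxy-6-methylphthalate, via oxanorbornadiene diester 3 (not isolated)
Conditions: neat, 40 °C; then BF3·OEt2 (20 mol %), CH2Cl2, 0 °C → rt
Reagents that add atoms: none
Why: Diels–Alder addition of the furan to the acetylenic diester gives 3, and Lewis-acid opening of the oxygen bridge at the methyl-bearing tertiary bridgehead, followed by hydride shift and enolisation, should aromatise it with the hydroxyl on the former CH bridgehead, para to the methyl group.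

Step 2
Reactants: 4 dimethyl 3-hydroxy-6-methylphthalate
Product: 5 2,3-bis(hydroxymethyl)-4-methylphenol
Conditions: LiAlH4 (excess), THF, 0 °C → reflux; mildly acidic aqueous work-up
Reagents that add atoms: none
Why: Hydride reduction of both aryl esters to benzylic alcohols should proceed cleanly, the aluminium phenoxide formed in the flask being inert.

Step 3
Reactants: 5 2,3-bis(hydroxymethyl)-4-methylphenol
Product: 6 (2,2,6-trimethyl-4H-1,3-benzodioxin-5-yl)methanol
Conditions: 2,2-dimethoxypropane, TsOH·H2O (cat.), acetone, rt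
Reagents that add atoms: 2,2-dimethoxypropane COC(C)(C)OC
Why: Acetonide formation under equilibrating acid catalysis should favour the six-membered aryl alkyl ketal across the phenol and its ortho CH2OH (the behaviour of salicyl alcohols) over the seven-membered ketal across the two benzylic alcohols, which leaves only the future C6 hydroxyl free.

Step 4
Reactants: 6 (2,2,6-trimethyl-4H-1,3-benzodioxin-5-yl)methanol
Product: 7 5-(bromomethyl)-2,2,6-trimethyl-4H-1,3-benzodioxine
Conditions: CBr4, PPh3, CH2Cl2, 0 °C; used at once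
Reagents that add atoms: carbon tetrabromide BrC(Br)(Br)Br
Why: Appel bromination converts the only free, primary benzylic alcohol into the bromide under neutral conditions that spare the acid-labile ketal.

Step 5
Reactants: 8 4-(benzyloxy)butanoic acid; 9 (S)-4-benzyloxazolidin-2-one
Product: 11 (S)-4-benzyl-3-[4-(benzyloxy)butanoyl]oxazolidin-2-one, via mixed pivalic anhydride 10 (not isolated)
Conditions: PivCl, Et3N, THF, −20 °C; then 9, LiCl, −20 °C → rt
Reagents that add atoms: none
Why: N-acylation of the oxazolidinone through the mixed pivalic anhydride with LiCl/Et3N activation is the standard loading of an Evans auxiliary.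

Step 6
Reactants: 11 (S)-4-benzyl-3-[4-(benzyloxy)butanoyl]oxazolidin-2-one; 7 5-(bromomethyl)-2,2,6-trimethyl-4H-1,3-benzodioxine
Product: 13 (S)-4-benzyl-3-{(S)-4-(benzyloxy)-2-[(2,2,6-trimethyl-4H-1,3-benzodioxin-5-yl)methyl]butanoyl}oxazolidin-2-one, via sodium Z-enolate 12 (not isolated)
Conditions: NaHMDS, THF, −78 °C; then 7, −78 → −40 °C
Reagents that add atoms: none
Why: Evans alkylation, in which the chelated sodium Z-enolate is benzylated on the face opposite the benzyl group of the (S)-auxiliary, should set C7 as (S) and form C6–C7; the diastereomer is purified here.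

Step 7
Reactants: 13 alkylated imide
Product: 14 (S)-4-(benzyloxy)-2-[(2,2,6-trimethyl-4H-1,3-benzodioxin-5-yl)methyl]butan-1-ol
Conditions: LiBH4, THF/H2O (1 equiv), 0 °C
Reagents that add atoms: none
Why: Reductive cleavage of the imide at its exocyclic carbonyl gives the primary alcohol C11–OH without touching C7 and returns the auxiliary.

Step 8
Reactants: 14 primary alcohol
Product: 15 (S)-4-(benzyloxy)-2-[(2,2,6-trimethyl-4H-1,3-benzodioxin-5-yl)methyl]butyl pivalate
Conditions: PivCl, pyridine, DMAP (cat.), CH2Cl2, 0 °C → rt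
Reagents that add atoms: pivaloyl chloride CC(C)(C)C(Cl)=O
Why: Acylation of the primary alcohol gives an ester that should survive hydrogenolysis, aqueous acid and the phenoxide step, and that can later be removed beside a silyl ether.

Step 9
Reactants: 15 benzyl ether pivalate
Product: 16 (S)-4-hydroxy-2-[(2,2,6-trimethyl-4H-1,3-benzodioxin-5-yl)methyl]butyl pivalate
Conditions: H2 (1 atm), 10% Pd/C, EtOAc, rt
Reagents that add atoms: none
Why: Hydrogenolysis should remove the unhindered benzyl ether, while the ketal C–O bond at the doubly ortho-substituted benzylic position is expected to survive in a non-acidic solvent.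

Step 10
Reactants: 16 primary alcohol C9–OH
Product: 17 (S)-4-[(methylsulfonyl)oxy]-2-[(2,2,6-trimethyl-4H-1,3-benzodioxin-5-yl)methyl]butyl pivalate
Conditions: MsCl, Et3N, CH2Cl2, 0 °C
Reagents that add atoms: methanesulfonyl chloride CS(Cl)(=O)=O
Why: Mesylation of the primary alcohol is done while the phenol is still masked, so that no aryl sulfonate can form.

Step 11
Reactants: 17 acetonide mesylate
Product: 18 (S)-2-[3-hydroxy-2-(hydroxymethyl)-6-methylbenzyl]-4-[(methylsulfonyl)oxy]butyl pivalate
Conditions: AcOH/H2O/THF (3:1:1), 45 °C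
Reagents that add atoms: none
Why: Mild acid hydrolysis of the aryl alkyl ketal frees the phenol and C15–OH, while the pivalate and the primary mesylate should be untouched.

Step 12
Reactants: 18 phenol diol mesylate
Product: 19 (S)-2-[2-({[tert-butyl(diphenyl)silyl]oxy}methyl)-3-hydroxy-6-methylbenzyl]-4-[(methylsulfonyl)oxy]butyl pivalate
Conditions: TBDPSCl (1.1 equiv), imidazole, CH2Cl2, 0 °C → rt
Reagents that add atoms: tert-butyl(chloro)diphenylsilane CC(C)(C)[Si](Cl)(c1ccccc1)c1ccccc1
Why: Chemoselective silylation should work because, under imidazole conditions, the neutral primary alcohol is silylated much faster than the hydrogen-bonded, ortho-substituted phenol.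

Step 13
Reactants: 19 phenol mesylate (key-step precursor)
Product: 21 (7R,10S)-15-(tert-butyldiphenylsilyloxy)-11-(pivaloyloxy)-12,13-dinoreudesma-1,4-dien-3-one, via potassium phenoxide 20 (not isolated)
Conditions: KOtBu (1.05 equiv), t-BuOH, 0.01 M, 25 → 60 °C
Reagents that add atoms: none
Why: KOtBu deprotonates only the phenol, and the ambident phenoxide 20 displaces the primary mesylate through its para carbon C10 in an intramolecular SN2 reaction, so that C9–C10 forms while the arene becomes the cross-conjugated cyclohexa-2,5-dienone; the closest known reaction type is the base-mediated alkylative dearomatisation of phenols by aryl participation of the Ar2-6 kind. Ring B (C5–C6–C7–C8–C9–C10) closes 6-exo-tet, C9 approaching C10 perpendicular to the ring plane with the mesylate leaving outside the new ring. The new quaternary stereocentre C10 is controlled by C7: in the chair-like transition state the CH2OPiv group is equatorial, which places C9 on the face that leaves the methyl group axial in ring B and cis to the C7 substituent (7β,10β). The step needs para-C over ortho-C (C4) alkylation; O-alkylation would require an eight-membered meta-bridged ring, the tert-butanol-solvated potassium phenoxide should react at the oxygen-remote para carbon, and attack at C4 would build a quaternary centre next to the bulky CH2OTBDPS group and give the less stable linearly conjugated 2,4-dienone. As C4 and C10 both carry carbon substituents no rearomatisation is possible, and high dilution should suppress intermolecular alkylation.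

Step 14
Reactants: 21 dienone
Product: 22 (7R,10S)-15-(tert-butyldiphenylsilyloxy)-11-(pivaloyloxy)-12,13-dinoreudesm-4-en-3-one
Conditions: H2 (1 atm), RhCl(PPh3)3 (5 mol %), benzene/EtOH (1:1), rt
Reagents that add atoms: none
Why: Homogeneous hydrogenation with RhCl(PPh3)3 should saturate the cis-disubstituted C1=C2 bond of the cross-conjugated dienone and leave the tetrasubstituted C4=C5 bond, as it does with steroidal 1,4-dien-3-ones.

Step 15
Reactants: 22 enone
Product: 23 (3S,7R,10S)-15-(tert-butyldiphenylsilyloxy)-11-(pivaloyloxy)-12,13-dinoreudesm-4-en-3β-ol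
Conditions: NaBH4, CeCl3·7H2O, MeOH, −40 → 0 °C
Reagents that add atoms: none
Why: Luche reduction is 1,2-selective, and axial hydride delivery from the α face of the 10β-methyl octalone should give the pseudo-equatorial 3β alcohol, as with steroidal 4-en-3-ones.

Step 16
Reactants: 23 allylic alcohol
Product: 27 (5R,7R,10R)-15-(tert-butyldiphenylsilyloxy)-11-(pivaloyloxy)-12,13-dinoreudesm-3-ene, via Mitsunobu hydrazone adduct 24 (not isolated), via N-aminosulfonamide 25 (not isolated), via allylic diazene 26 (not isolated)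
Conditions: IPNBSH (N'-isopropylidene-2-nitrobenzenesulfonohydrazide), PPh3, DEAD, THF, 0 → 23 °C; then CF3CH2OH/H2O (1:1), 23 °C
Reagents that add atoms: none
Why: Mitsunobu displacement of the 3β alcohol by the sulfonyl hydrazone nitrogen with inversion, hydrazone hydrolysis and loss of the sulfinic acid give the 3α allylic diazene, whose retro-ene loss of N2 delivers hydrogen suprafacially to the α face of C5 and moves the alkene to C3–C4 (reductive 1,3-transposition), setting the trans ring fusion.

Step 17
Reactants: 27 pivalate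
Product: 28 (5R,7R,10R)-15-(tert-butyldiphenylsilyloxy)-12,13-dinoreudesm-3-en-11-ol
Conditions: iBu2AlH (2.5 equiv), CH2Cl2, −78 °C
Reagents that add atoms: none
Why: Reductive cleavage of the pivalate by the aluminium hydride frees C11–OH; the silyl ether and the trisubstituted alkene are inert.

Step 18
Reactants: 28 primary alcohol
Product: 29 (5R,7R,10R)-15-(tert-butyldiphenylsilyloxy)-12,13-dinoreudesm-3-en-11-al
Conditions: Dess–Martin periodinane, NaHCO3, CH2Cl2, 0 °C → rt
Reagents that add atoms: none
Why: Dess–Martin oxidation gives the aldehyde under buffered conditions, and the formyl group at C7 is already in the equatorial, thermodynamically preferred position.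

Step 19
Reactants: 29 aldehyde
Product: 30 (5R,7R,10R)-15-(tert-butyldiphenylsilyloxy)-12-noreudesm-3-en-11(13)-yne
Conditions: dimethyl (1-diazo-2-oxopropyl)phosphonate, K2CO3, MeOH, 0 °C → rt
Reagents that add atoms: dimethyl (1-diazo-2-oxopropyl)phosphonate CC(=O)C(=[N+]=[N-])P(=O)(OC)OC
Why: Ohira–Bestmann homologation adds C13 and gives the terminal alkyne; the mild base cannot erode C7 because its substituent is already equatorial.

Step 20
Reactants: 30 terminal alkyne
Product: 31 2-(trimethylsilyl)ethyl (5R,7R,10R)-15-(tert-butyldiphenylsilyloxy)eudesma-3,11(13)-dien-12-oate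
Conditions: Pd(OAc)2 (2 mol %), 2-(diphenylphosphino)pyridine (20 mol %), CH3SO3H (20 mol %), CO (20 bar), Me3SiCH2CH2OH (5 equiv), toluene, 50 °C
Reagents that add atoms: carbon monoxide [C-]#[O+]; 2-(trimethylsilyl)ethanol C[Si](C)(C)CCO
Why: Palladium-catalysed Markovnikov hydroalkoxycarbonylation of a terminal alkyne with a pyridylphosphine/acid system should give the 2-substituted acrylate, the acid being buffered by the ligand so that the TBDPS ether survives.

Step 21
Reactants: 31 silyl ether
Product: 32 2-(trimethylsilyl)ethyl (5R,7R,10R)-15-hydroxyeudesma-3,11(13)-dien-12-oate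
Conditions: HF·pyridine, pyridine/THF, 0 °C → rt
Reagents that add atoms: none
Why: Acidic fluoride should cleave the primary allylic silyl ether, whereas the 2-(trimethylsilyl)ethyl ester needs basic fluoride and should stay.

Step 22
Reactants: 32 allylic alcohol; 33 2-(diphenoxyphosphoryl)acetic acid
Product: 34 2-(trimethylsilyl)ethyl (5R,7R,10R)-15-[2-(diphenoxyphosphoryl)acetoxy]eudesma-3,11(13)-dien-12-oate
Conditions: DCC, DMAP (cat.), CH2Cl2, 0 °C → rt
Reagents that add atoms: none
Why: Steglich esterification of the unhindered primary allylic alcohol with the phosphonoacetic acid installs the olefination handle.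

Step 23
Reactants: 34 phosphonoacetate; 35 4-{[tert-butyl(dimethyl)silyl]oxy}benzaldehyde
Product: 37 2-(trimethylsilyl)ethyl (5R,7R,10R)-15-{[(Z)-3-(4-{[tert-butyl(dimethyl)silyl]oxy}phenyl)prop-2-enoyl]oxy}eudesma-3,11(13)-dien-12-oate, via sodium phosphonoacetate anion 36 (not isolated)
Conditions: NaH (1.0 equiv), THF, 0 °C; then 35, −78 → −20 °C, dark
Reagents that add atoms: none
Why: Ando-type Horner–Wadsworth–Emmons olefination with a diaryl phosphonoacetate should give the Z-cinnamate under kinetic control, because the electron-poor phosphonate makes oxaphosphetane collapse fast and irreversible.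

Step 24
Reactants: 37 bis-silyl protected ester
Product: 38 (5R,7R,10R)-15-{[(Z)-3-(4-hydroxyphenyl)prop-2-enoyl]oxy}eudesma-3,11(13)-dien-12-oic acid (CNP0183482.1)
Conditions: TBAF (3 equiv), THF, 0 °C → rt, dark; aq. NH4Cl
Reagents that add atoms: none
Why: Fluoride cleaves the aryl silyl ether and triggers β-elimination of the 2-(trimethylsilyl)ethyl ester in one operation, conditions that should leave the allylic Z-cinnamate and the alkenes untouched.

Compound list
1 | 2-methylfuran | Cc1ccco1 | starting material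
2 | dimethyl acetylenedicarboxylate | COC(=O)C#CC(=O)OC | starting material
3 | dimethyl 1-methyl-7-oxabicyclo[2.2.1]hepta-2,5-diene-2,3-dicarboxylate (racemic, not isolated) | CC12C=CC(O1)C(C(=O)OC)=C2C(=O)OC | intermediate
4 | dimethyl 3-hydroxy-6-methylphthalate | COC(=O)c1c(O)ccc(C)c1C(=O)OC | intermediate
5 | 2,3-bis(hydroxymethyl)-4-methylphenol | Cc1ccc(O)c(CO)c1CO | intermediate
6 | (2,2,6-trimethyl-4H-1,3-benzodioxin-5-yl)methanol | Cc1ccc2OC(C)(C)OCc2c1CO | intermediate
7 | 5-(bromomethyl)-2,2,6-trimethyl-4H-1,3-benzodioxine | Cc1ccc2OC(C)(C)OCc2c1CBr | intermediate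
8 | 4-(benzyloxy)butanoic acid | OC(=O)CCCOCc1ccccc1 | starting material
9 | (S)-4-benzyloxazolidin-2-one | O=C1N[C@@H](Cc2ccccc2)CO1 | starting material
10 | 4-(benzyloxy)butanoic pivalic anhydride (not isolated) | CC(C)(C)C(=O)OC(=O)CCCOCc1ccccc1 | intermediate
11 | (S)-4-benzyl-3-[4-(benzyloxy)butanoyl]oxazolidin-2-one | O=C(CCCOCc1ccccc1)N1C(=O)OC[C@@H]1Cc1ccccc1 | intermediate
12 | sodium Z-enolate of 11 (not isolated) | [Na+].[O-]/C(=C\CCOCc1ccccc1)N1C(=O)OC[C@@H]1Cc1ccccc1 | intermediate
13 | (S)-4-benzyl-3-{(S)-4-(benzyloxy)-2-[(2,2,6-trimethyl-4H-1,3-benzodioxin-5-yl)methyl]butanoyl}oxazolidin-2-one | Cc1ccc2OC(C)(C)OCc2c1C[C@H](C(=O)N1C(=O)OC[C@@H]1Cc1ccccc1)CCOCc1ccccc1 | intermediate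
14 | (S)-4-(benzyloxy)-2-[(2,2,6-trimethyl-4H-1,3-benzodioxin-5-yl)methyl]butan-1-ol | Cc1ccc2OC(C)(C)OCc2c1C[C@H](CO)CCOCc1ccccc1 | intermediate
15 | (S)-4-(benzyloxy)-2-[(2,2,6-trimethyl-4H-1,3-benzodioxin-5-yl)methyl]butyl pivalate | Cc1ccc2OC(C)(C)OCc2c1C[C@H](COC(=O)C(C)(C)C)CCOCc1ccccc1 | intermediate
16 | (S)-4-hydroxy-2-[(2,2,6-trimethyl-4H-1,3-benzodioxin-5-yl)methyl]butyl pivalate | Cc1ccc2OC(C)(C)OCc2c1C[C@H](COC(=O)C(C)(C)C)CCO | intermediate
17 | (S)-4-[(methylsulfonyl)oxy]-2-[(2,2,6-trimethyl-4H-1,3-benzodioxin-5-yl)methyl]butyl pivalate | Cc1ccc2OC(C)(C)OCc2c1C[C@H](COC(=O)C(C)(C)C)CCOS(C)(=O)=O | intermediate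
18 | (S)-2-[3-hydroxy-2-(hydroxymethyl)-6-methylbenzyl]-4-[(methylsulfonyl)oxy]butyl pivalate | Cc1ccc(O)c(CO)c1C[C@H](COC(=O)C(C)(C)C)CCOS(C)(=O)=O | intermediate
19 | (S)-2-[2-({[tert-butyl(diphenyl)silyl]oxy}methyl)-3-hydroxy-6-methylbenzyl]-4-[(methylsulfonyl)oxy]butyl pivalate (key-step precursor) | Cc1ccc(O)c(CO[Si](c2ccccc2)(c2ccccc2)C(C)(C)C)c1C[C@H](COC(=O)C(C)(C)C)CCOS(C)(=O)=O | intermediate
20 | potassium phenoxide of 19 (not isolated) | Cc1ccc([O-])c(CO[Si](c2ccccc2)(c2ccccc2)C(C)(C)C)c1C[C@H](COC(=O)C(C)(C)C)CCOS(C)(=O)=O.[K+] | intermediate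
21 | (7R,10S)-15-(tert-butyldiphenylsilyloxy)-11-(pivaloyloxy)-12,13-dinoreudesma-1,4-dien-3-one (7β-CH2OPiv, 10β-CH3; key-step product) | CC(C)(C)C(=O)OC[C@@H]1CC[C@@]2(C)C=CC(=O)C(CO[Si](c3ccccc3)(c3ccccc3)C(C)(C)C)=C2C1 | intermediate
22 | (7R,10S)-15-(tert-butyldiphenylsilyloxy)-11-(pivaloyloxy)-12,13-dinoreudesm-4-en-3-one | CC(C)(C)C(=O)OC[C@@H]1CC[C@@]2(C)CCC(=O)C(CO[Si](c3ccccc3)(c3ccccc3)C(C)(C)C)=C2C1 | intermediate
23 | (3S,7R,10S)-15-(tert-butyldiphenylsilyloxy)-11-(pivaloyloxy)-12,13-dinoreudesm-4-en-3β-ol | CC(C)(C)C(=O)OC[C@@H]1CC[C@@]2(C)CC[C@H](O)C(CO[Si](c3ccccc3)(c3ccccc3)C(C)(C)C)=C2C1 | intermediate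
24 | 3α-[N-(2-nitrophenylsulfonyl)-N'-isopropylidenehydrazino] adduct of 23 (not isolated) | CC(C)(C)C(=O)OC[C@@H]1CC[C@@]2(C)CC[C@@H](N(N=C(C)C)S(=O)(=O)c3ccccc3[N+](=O)[O-])C(CO[Si](c3ccccc3)(c3ccccc3)C(C)(C)C)=C2C1 | intermediate
25 | 3α-[N-amino-N-(2-nitrophenylsulfonyl)amino] compound (not isolated) | CC(C)(C)C(=O)OC[C@@H]1CC[C@@]2(C)CC[C@@H](N(N)S(=O)(=O)c3ccccc3[N+](=O)[O-])C(CO[Si](c3ccccc3)(c3ccccc3)C(C)(C)C)=C2C1 | intermediate
26 | 3α-diazenyl compound (not isolated) | CC(C)(C)C(=O)OC[C@@H]1CC[C@@]2(C)CC[C@@H](N=N)C(CO[Si](c3ccccc3)(c3ccccc3)C(C)(C)C)=C2C1 | intermediate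
27 | (5R,7R,10R)-15-(tert-butyldiphenylsilyloxy)-11-(pivaloyloxy)-12,13-dinoreudesm-3-ene (5α-H) | CC(C)(C)C(=O)OC[C@@H]1CC[C@@]2(C)CCC=C(CO[Si](c3ccccc3)(c3ccccc3)C(C)(C)C)[C@@H]2C1 | intermediate
28 | (5R,7R,10R)-15-(tert-butyldiphenylsilyloxy)-12,13-dinoreudesm-3-en-11-ol | OC[C@@H]1CC[C@@]2(C)CCC=C(CO[Si](c3ccccc3)(c3ccccc3)C(C)(C)C)[C@@H]2C1 | intermediate
29 | (5R,7R,10R)-15-(tert-butyldiphenylsilyloxy)-12,13-dinoreudesm-3-en-11-al | O=C[C@@H]1CC[C@@]2(C)CCC=C(CO[Si](c3ccccc3)(c3ccccc3)C(C)(C)C)[C@@H]2C1 | intermediate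
30 | (5R,7R,10R)-15-(tert-butyldiphenylsilyloxy)-12-noreudesm-3-en-11(13)-yne | C#C[C@@H]1CC[C@@]2(C)CCC=C(CO[Si](c3ccccc3)(c3ccccc3)C(C)(C)C)[C@@H]2C1 | intermediate
31 | 2-(trimethylsilyl)ethyl (5R,7R,10R)-15-(tert-butyldiphenylsilyloxy)eudesma-3,11(13)-dien-12-oate | C=C(C(=O)OCC[Si](C)(C)C)[C@@H]1CC[C@@]2(C)CCC=C(CO[Si](c3ccccc3)(c3ccccc3)C(C)(C)C)[C@@H]2C1 | intermediate
32 | 2-(trimethylsilyl)ethyl (5R,7R,10R)-15-hydroxyeudesma-3,11(13)-dien-12-oate | C=C(C(=O)OCC[Si](C)(C)C)[C@@H]1CC[C@@]2(C)CCC=C(CO)[C@@H]2C1 | intermediate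
33 | 2-(diphenoxyphosphoryl)acetic acid | OC(=O)CP(=O)(Oc1ccccc1)Oc1ccccc1 | starting material
34 | 2-(trimethylsilyl)ethyl (5R,7R,10R)-15-[2-(diphenoxyphosphoryl)acetoxy]eudesma-3,11(13)-dien-12-oate | C=C(C(=O)OCC[Si](C)(C)C)[C@@H]1CC[C@@]2(C)CCC=C(COC(=O)CP(=O)(Oc3ccccc3)Oc3ccccc3)[C@@H]2C1 | intermediate
35 | 4-{[tert-butyl(dimethyl)silyl]oxy}benzaldehyde | O=Cc1ccc(O[Si](C)(C)C(C)(C)C)cc1 | starting material
36 | sodium salt of the phosphonoacetate carbanion of 34 (not isolated) | [Na+].C=C(C(=O)OCC[Si](C)(C)C)[C@@H]1CC[C@@]2(C)CCC=C(COC(=O)[CH-]P(=O)(Oc3ccccc3)Oc3ccccc3)[C@@H]2C1 | intermediate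
37 | 2-(trimethylsilyl)ethyl (5R,7R,10R)-15-{[(Z)-3-(4-{[tert-butyl(dimethyl)silyl]oxy}phenyl)prop-2-enoyl]oxy}eudesma-3,11(13)-dien-12-oate | C=C(C(=O)OCC[Si](C)(C)C)[C@@H]1CC[C@@]2(C)CCC=C(COC(=O)/C=C\c3ccc(O[Si](C)(C)C(C)(C)C)cc3)[C@@H]2C1 | intermediate
38 | (5R,7R,10R)-15-{[(Z)-3-(4-hydroxyphenyl)prop-2-enoyl]oxy}eudesma-3,11(13)-dien-12-oic acid | C=C(C(=O)O)[C@@H]1CC[C@@]2(C)CCC=C(COC(=O)/C=C\c3ccc(O)cc3)[C@@H]2C1 | target

Total step count: 24
Longest linear sequence: 23 steps (steps 1–4 and 6–24, from 2-methylfuran)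

Steps most likely to fail

1. Step 13 (key step). What may go wrong: alkylation through the ortho carbon C4 competing with the para carbon C10, or incomplete facial discrimination at C10 by the C7 substituent. Fallback: the anionic phenoxide chemistry is replaced by an electrophile-driven closure of the neutral phenol. The fallback sets out from 19, which is converted with NaI in acetone into (S)-2-[2-({[tert-butyl(diphenyl)silyl]oxy}methyl)-3-hydroxy-6-methylbenzyl]-4-iodobutyl pivalate F1. Treatment of F1 with AgOTf and 2,6-di-tert-butyl-4-methylpyridine in (CF3)2CHOH should close ring B by silver-assisted aryl participation, a dearomatising Friedel–Crafts-type alkylation, and loss of the phenolic proton from the oxocarbenium ion gives the dienone. The hydrogen-bonding solvent shields the hydroxyl and its neighbour C4, so attack is expected at C10. The fallback comes back to the route at 21.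

2. Step 16. What may go wrong: slow or SN2′-type Mitsunobu displacement at the hindered allylic C3, or elimination to a diene before the diazene can form. Fallback: hydride is delivered by palladium instead of a diazene. The fallback sets out from 23, which is formylated with acetic formic anhydride and pyridine to (3S,7R,10S)-15-(tert-butyldiphenylsilyloxy)-11-(pivaloyloxy)-12,13-dinoreudesm-4-en-3β-yl formate F2. With Pd(OAc)2 and PBu3 in THF at room temperature, ionisation with inversion puts palladium on the α face, decarboxylation of the formate gives a palladium hydride, and hydride transfer to the more substituted allyl terminus C5 on that α face should give the 5α-H 3-ene. The fallback comes back to the route at 27.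

3. Step 20. What may go wrong: poor branched-to-linear selectivity in the carbonylation, or acid-induced hydration of the alkyne and loss of the silyl ether. Fallback: the acrylate is built by carbonylation of an enol triflate. The fallback sets out from 30, which is hydrated (Ph3PAuCl/AgOTf, aqueous MeOH) to (5R,7R,10R)-15-(tert-butyldiphenylsilyloxy)-12-noreudesm-3-en-11-one F3. Kinetic enolisation on the methyl side (KHMDS, THF, −78 °C) and trapping with PhNTf2 give (5R,7R,10R)-15-(tert-butyldiphenylsilyloxy)-12-noreudesma-3,11(13)-dien-11-yl trifluoromethanesulfonate F4. Carbonylation of F4 (Pd(OAc)2, PPh3, CO 1 atm, Et3N, Me3SiCH2CH2OH, DMF, rt) comes back to the route at 31.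

Further compounds
F1 | step 13 | (S)-2-[2-({[tert-butyl(diphenyl)silyl]oxy}methyl)-3-hydroxy-6-methylbenzyl]-4-iodobutyl pivalate | Cc1ccc(O)c(CO[Si](c2ccccc2)(c2ccccc2)C(C)(C)C)c1C[C@H](COC(=O)C(C)(C)C)CCI
F2 | step 16 | (3S,7R,10S)-15-(tert-butyldiphenylsilyloxy)-11-(pivaloyloxy)-12,13-dinoreudesm-4-en-3β-yl formate | CC(C)(C)C(=O)OC[C@@H]1CC[C@@]2(C)CC[C@H](OC=O)C(CO[Si](c3ccccc3)(c3ccccc3)C(C)(C)C)=C2C1
F3 | step 20 | (5R,7R,10R)-15-(tert-butyldiphenylsilyloxy)-12-noreudesm-3-en-11-one | CC(=O)[C@@H]1CC[C@@]2(C)CCC=C(CO[Si](c3ccccc3)(c3ccccc3)C(C)(C)C)[C@@H]2C1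
F4 | step 20 | (5R,7R,10R)-15-(tert-butyldiphenylsilyloxy)-12-noreudesma-3,11(13)-dien-11-yl trifluoromethanesulfonate | C=C(OS(=O)(=O)C(F)(F)F)[C@@H]1CC[C@@]2(C)CCC=C(CO[Si](c3ccccc3)(c3ccccc3)C(C)(C)C)[C@@H]2C1
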